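**Plan**

- Cuts (germacrane numbering): first C1–OOH (Schenck ene reaction of a C1=C10 olefin carrying the C14 methyl), the C8–O ester and the C15 acetate; then, together, the C6–C7 bond and the lactone C12–O bond; then C7–C11, C1–C2, C3–C4 and C9–C10 of the open chain.
- Enabling feature: the α-methylene-γ-butyrolactone contains the array O–C6–C7–C11(=C13H2)–C12=O, a homoallylic-alcohol retron, and C6–C7 is shared by the five-membered lactone and the ten-membered carbocycle. An umpoled 2-(methoxycarbonyl)allyl unit (C13–C11=C7) adding to a C6 aldehyde therefore makes both rings, C6, C7 and the exocyclic methylene in one event; both carbons are electrophilic in the precursor (enal carbon, enoate β-carbon) and are joined by polarity reversal at chromium.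
- Forward: diene alcohol 5 (C2–C6, C15) from 2-butyne-1,4-diol and alkenyl iodide 13 (C1, C7–C14) from (R)-glycidol are joined at C1–C2; oxidation and SN2' bromination give the seco enal–bromide 17; ring closure gives the carbocycle and then the lactone; desilylation, acetylation at O15, acylation at O8 and the ene reaction finish the route.
- Stereochemistry: C8 from (R)-glycidol; C7 and C6 from C8 in the ring closure (allylic strain and chair transition state, cis-fused lactone); C1 from outer-face attack of singlet oxygen on the macrocycle; the side-chain carbinol from the (R)-butane-1,2,4-triol acetonide 23; olefin geometries from trans-hydroalumination (C4=C5), syn-carboalumination (C1=C10) and the Baylis–Hillman bromide (C7=C11).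

Key step: step 12

Remark: C-numbers in the explanations are germacrane numbers (C1 = CH–OOH, C4 carries C15H2OAc, C6 = lactone CH–O, C7 = ring-fusion CH, C8 = CH–O-acyl, C10 carries C14, C11 carries C13), locants inside systematic names of open-chain compounds are those of the name, and the C4=C5 olefin (C3 and C6 cis) is E by the sequence rule.

**Step 1**
Reactants: 1 2-butyne-1,4-diol
Product: 2 4-[(tert-butyldimethylsilyl)oxy]but-2-yn-1-ol
Conditions: NaH (1.0 equiv), THF, 0 °C; TBSCl (1.0 equiv), 0 °C to rt
Reagents that add atoms: tert-butyldimethylsilyl chloride, CC(C)(C)[Si](C)(C)Cl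
Why: Monosilylation of a symmetrical diol through its sparingly soluble monosodium alkoxide differentiates the future C15 oxygen (silylated) from the future C6 oxygen (free).

**Step 2**
Reactants: 2 4-[(tert-butyldimethylsilyl)oxy]but-2-yn-1-ol
Product: 4 (2Z)-4-[(tert-butyldimethylsilyl)oxy]-3-iodobut-2-en-1-ol, via cyclic sodium alkenylaluminate 3 (not isolated)
Conditions: NaAlH2(OCH2CH2OMe)2 (Red-Al, 1.3 equiv), THF, 0 °C; then I2, THF, −78 to 0 °C
Reagents that add atoms: iodine, [I][I]
Why: Hydroxyl-directed trans-hydroalumination of the propargylic alcohol puts aluminium on the distal alkyne carbon (C4) cis to the carbinol, and iodinolysis with retention gives the (Z)-iodide, which fixes C6 trans to C15 and reserves the position cis to C6 for C3.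

**Step 3**
Reactants: 4 (2Z)-4-[(tert-butyldimethylsilyl)oxy]-3-iodobut-2-en-1-ol
Product: 5 (2E)-3-{[(tert-butyldimethylsilyl)oxy]methyl}penta-2,4-dien-1-ol
Conditions: Bu3SnCH=CH2 (1.2 equiv), PdCl2(MeCN)2 (5 mol%), DMF, rt
Reagents that add atoms: tributyl(vinyl)stannane, C=C[Sn](CCCC)(CCCC)CCCC
Why: Stille coupling of an alkenyl iodide proceeds with retention of olefin geometry, tolerates the free allylic alcohol and installs C3 and C2 as a vinyl group.

**Step 4**
Reactants: 6 (R)-glycidol
Product: 7 (2S)-pent-4-yne-1,2-diol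
Conditions: LiC≡CH·H2NCH2CH2NH2 (2.5 equiv), DMSO, 0 °C to rt
Reagents that add atoms: lithium acetylide ethylenediamine complex, [Li+].[C-]#C.NCCN
Why: SN2 opening of the terminal epoxide carbon by acetylide forms C9–C10 without touching the stereocentre, so C8 comes from the chiral pool (the descriptor changes from R to S only because the ranking of the two CH2 groups changes, and Payne equilibration of glycidol alkoxide is degenerate).

**Step 5**
Reactants: 7 (2S)-pent-4-yne-1,2-diol
Product: 8 (2S)-1,2-bis[(triethylsilyl)oxy]pent-4-yne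
Conditions: TESCl (2.4 equiv), imidazole, DMF, 0 °C to rt
Reagents that add atoms: chlorotriethylsilane, CC[Si](Cl)(CC)CC
Why: Standard bis-silylation, with triethylsilyl chosen because the primary ether can later be oxidized directly while the secondary ether at C8 is kept until after the ring closure.

**Step 6**
Reactants: 8 (2S)-1,2-bis[(triethylsilyl)oxy]pent-4-yne
Product: 10 (2S,4E)-5-iodo-4-methyl-1,2-bis[(triethylsilyl)oxy]pent-4-ene, via alkenyldimethylalane 9 (not isolated)
Conditions: AlMe3 (2.5 equiv), Cp2ZrCl2 (0.25 equiv), CH2Cl2, 0 °C to rt; then I2, THF, −30 °C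
Reagents that add atoms: trimethylaluminium, C[Al](C)C; iodine, [I][I]
Why: Zirconium-catalysed Negishi carboalumination adds the C14 methyl and aluminium syn across the terminal alkyne with methyl on the internal carbon, and iodinolysis with retention gives the (E)-iodide that defines the C1=C10 geometry.

**Step 7**
Reactants: 10 (2S,4E)-5-iodo-4-methyl-1,2-bis[(triethylsilyl)oxy]pent-4-ene
Product: 11 (2S,4E)-5-iodo-4-methyl-2-[(triethylsilyl)oxy]pent-4-enal
Conditions: (COCl)2 (3 equiv), DMSO (6 equiv), CH2Cl2, −78 to −30 °C; then Et3N, −78 to 0 °C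
Reagents that add atoms: none
Why: Under Swern conditions a primary triethylsilyl ether is cleaved by the chlorosulfonium salt and oxidized in the same operation to the aldehyde while the secondary triethylsilyl ether is retained, and the α-silyloxy aldehyde is used at once to avoid epimerization at C8.

**Step 8**
Reactants: 11 (2S,4E)-5-iodo-4-methyl-2-[(triethylsilyl)oxy]pent-4-enal; 12 methyl acrylate
Product: 13 methyl (4S,6E)-3-hydroxy-7-iodo-6-methyl-2-methylidene-4-[(triethylsilyl)oxy]hept-6-enoate (C3 epimers)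
Conditions: DABCO (1.0 equiv), methyl acrylate (10 equiv, neat), rt
Reagents that add atoms: none
Why: Morita–Baylis–Hillman reaction of the inductively activated α-silyloxy aldehyde attaches C11, C12 and C13 to C7, and the new carbinol centre, formed without control, becomes sp2 in step 11.

**Step 9**
Reactants: 5 (2E)-3-{[(tert-butyldimethylsilyl)oxy]methyl}penta-2,4-dien-1-ol; 13 methyl (4S,6E)-3-hydroxy-7-iodo-6-methyl-2-methylidene-4-[(triethylsilyl)oxy]hept-6-enoate
Product: 15 methyl (4S,6E,10E)-10-{[(tert-butyldimethylsilyl)oxy]methyl}-3,12-dihydroxy-6-methyl-2-methylidene-4-[(triethylsilyl)oxy]dodeca-6,10-dienoate (C3 epimers), via B-alkyl-9-BBN borinate 14 (not isolated)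
Conditions: 5, 9-BBN (2.2 equiv), THF, 0 °C to rt; then 13, PdCl2(dppf) (5 mol%), AsPh3, Cs2CO3, DMF/H2O, rt
Reagents that add atoms: none
Why: 9-BBN first converts the alcohol into its borinate and then hydroborates the unhindered terminal CH2 of the 1,3-diene, and B-alkyl Suzuki–Miyaura coupling with the (E)-alkenyl iodide forms C1–C2 with retention of both olefin geometries.

**Step 10**
Reactants: 15 methyl (4S,6E,10E)-10-{[(tert-butyldimethylsilyl)oxy]methyl}-3,12-dihydroxy-6-methyl-2-methylidene-4-[(triethylsilyl)oxy]dodeca-6,10-dienoate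
Product: 16 methyl (4S,6E,10E)-10-{[(tert-butyldimethylsilyl)oxy]methyl}-3-hydroxy-6-methyl-2-methylidene-12-oxo-4-[(triethylsilyl)oxy]dodeca-6,10-dienoate (C3 epimers)
Conditions: TEMPO (10 mol%), PhI(OAc)2 (1.1 equiv), CH2Cl2, rt
Reagents that add atoms: none
Why: Oxoammonium (TEMPO) oxidation is selective for the primary allylic alcohol over the hindered, electron-poor secondary Baylis–Hillman carbinol and gives the enal without isomerization of the C4=C5 bond.

**Step 11**
Reactants: 16 methyl (4S,6E,10E)-10-{[(tert-butyldimethylsilyl)oxy]methyl}-3-hydroxy-6-methyl-2-methylidene-12-oxo-4-[(triethylsilyl)oxy]dodeca-6,10-dienoate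
Product: 17 methyl (2Z,4S,6E,10E)-2-(bromomethyl)-10-{[(tert-butyldimethylsilyl)oxy]methyl}-6-methyl-12-oxo-4-[(triethylsilyl)oxy]dodeca-2,6,10-trienoate
Conditions: NBS (1.3 equiv), Me2S (1.5 equiv), CH2Cl2, −20 °C to rt
Reagents that add atoms: N-bromosuccinimide, O=C1CCC(=O)N1Br
Why: The bromodimethylsulfonium reagent converts Baylis–Hillman alcohols into 2-(bromomethyl)-2-enoates by SN2' displacement, and both C7 epimers converge on the olefin in which C8 is trans to the ester (Z by the sequence rule).

**Step 12**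
Reactants: 17 methyl (2Z,4S,6E,10E)-2-(bromomethyl)-10-{[(tert-butyldimethylsilyl)oxy]methyl}-6-methyl-12-oxo-4-[(triethylsilyl)oxy]dodeca-2,6,10-trienoate
Product: 20 (6S,7S,8S)-15-[(tert-butyldimethylsilyl)oxy]-8-[(triethylsilyl)oxy]germacra-1(10),4,11(13)-trien-12,6-olide, via allylchromium dichloride 18 (not isolated), via chromium alkoxide of the seco ester 19 (not isolated)
Conditions: CrCl2 (10 equiv), THF, 0.003 M (17 added by syringe pump), rt then 40 °C; aq NH4Cl
Reagents that add atoms: none
Why: Two equivalents of CrCl2 (divalent chromium) reduce the allylic C13–Br bond to the allylchromium species 18 (trivalent chromium), which reverses the polarity of the enoate β-carbon C7, so that C7 adds to the aldehyde carbon C6 with allylic transposition through a six-membered chair transition state (Cr–O6–C6–C7–C11–C13) to give alkoxide 19 with the exocyclic C11=C13 bond, and 19 then acylates itself on the C12 methyl ester. The closest known reaction type is the intramolecular Nozaki–Hiyama–Kishi (Barbier-type) allylation of aldehydes with 2-(bromomethyl)-2-enoates, which is established for medium-ring α-methylene-γ-butyrolactones. The C6–C7 bond closes the ten-membered carbocycle in a 10-exo-trig addition to the carbonyl group, and the O6–C12 bond closes the lactone in a 5-exo-trig acyl substitution. C6 relative to C7 is set by the chair: the (Z)-allylchromium places C8 axial on C7 and the aldehyde places C5 equatorial on C6, which gives the syn adduct and hence the cis-fused lactone (6S with 7R in the target). C7 relative to C8 is set by allylic 1,3-strain: H8 lies in the allyl plane facing C13H2, the C9 tether and the bulky triethylsilyloxy group occupy opposite faces, and the aldehyde can only arrive on the tether face, anti to the silyloxy group. The step needs ring closure to win over intermolecular allylation (high dilution, and the two trisubstituted olefins with C3 and C6 cis fold the chain), γ- over α-attack of the allyl unit (cyclic transition state), and survival of the δ-silyloxy group against reductive 1,4-elimination (covalent C–Cr bond, mild temperature).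

**Step 13**
Reactants: 20 (6S,7S,8S)-15-[(tert-butyldimethylsilyl)oxy]-8-[(triethylsilyl)oxy]germacra-1(10),4,11(13)-trien-12,6-olide
Product: 21 (6S,7R,8S)-8,15-dihydroxygermacra-1(10),4,11(13)-trien-12,6-olide
Conditions: HF·pyridine, pyridine, THF, 0 °C to rt
Reagents that add atoms: none
Why: Fluoride-mediated cleavage of both silyl ethers under buffered, non-basic conditions should leave the α-methylene lactone intact and avoid base-induced translactonization to O8.

**Step 14**
Reactants: 21 (6S,7R,8S)-8,15-dihydroxygermacra-1(10),4,11(13)-trien-12,6-olide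
Product: 22 (6S,7R,8S)-15-acetoxy-8-hydroxygermacra-1(10),4,11(13)-trien-12,6-olide
Conditions: AcCl (1.05 equiv), 2,4,6-collidine, CH2Cl2, −78 °C
Reagents that add atoms: acetyl chloride, CC(=O)Cl
Why: Kinetically controlled acylation with a weak hindered base acetylates the primary allylic C15 hydroxyl in preference to the secondary C8 hydroxyl flanked by the ring fusion.

**Step 15**
Reactants: 23 2-[(4R)-2,2-dimethyl-1,3-dioxolan-4-yl]ethanol
Product: 24 2-[(4R)-2,2-dimethyl-1,3-dioxolan-4-yl]acetaldehyde
Conditions: TEMPO (10 mol%), PhI(OAc)2 (1.1 equiv), CH2Cl2, rt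
Reagents that add atoms: none
Why: Mild oxoammonium (TEMPO) oxidation gives the β-alkoxy aldehyde without conditions that would open the acetonide or eliminate the β-oxygen.

**Step 16**
Reactants: 24 2-[(4R)-2,2-dimethyl-1,3-dioxolan-4-yl]acetaldehyde
Product: 25 2-[(4R)-2,2-dimethyl-1,3-dioxolan-4-yl]prop-2-enal
Conditions: 37% aq CH2O (1.5 equiv), pyrrolidine (10 mol%), EtCO2H (10 mol%), i-PrOH, 45 °C
Reagents that add atoms: formaldehyde, C=O
Why: Amine-catalysed Mannich condensation and elimination (organocatalytic α-methylenation of an aldehyde) installs the acrylate methylene at the CH2 group, and the stereocentre, which is not the enolized position, is retained.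

**Step 17**
Reactants: 25 2-[(4R)-2,2-dimethyl-1,3-dioxolan-4-yl]prop-2-enal
Product: 26 2-[(4R)-2,2-dimethyl-1,3-dioxolan-4-yl]prop-2-enoic acid
Conditions: NaClO2, NaH2PO4, 2-methylbut-2-ene, t-BuOH/H2O, 0 °C to rt
Reagents that add atoms: sodium chlorite, [Na+].[O-]Cl=O
Why: Pinnick oxidation converts α-substituted acroleins into acrylic acids without touching the olefin or the acetonide.

**Step 18**
Reactants: 22 (6S,7R,8S)-15-acetoxy-8-hydroxygermacra-1(10),4,11(13)-trien-12,6-olide; 26 2-[(4R)-2,2-dimethyl-1,3-dioxolan-4-yl]prop-2-enoic acid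
Product: 28 (6S,7R,8S)-15-acetoxy-8-{2-[(4R)-2,2-dimethyl-1,3-dioxolan-4-yl]prop-2-enoyloxy}germacra-1(10),4,11(13)-trien-12,6-olide, via mixed trichlorobenzoic anhydride 27 (not isolated)
Conditions: 26, 2,4,6-Cl3C6H2COCl, Et3N, THF, rt; then 22, DMAP, toluene, rt
Reagents that add atoms: none
Why: Yamaguchi esterification acylates the hindered secondary C8 alcohol with retention at C8 under conditions in common use for α-substituted acrylic acids.

**Step 19**
Reactants: 28 (6S,7R,8S)-15-acetoxy-8-{2-[(4R)-2,2-dimethyl-1,3-dioxolan-4-yl]prop-2-enoyloxy}germacra-1(10),4,11(13)-trien-12,6-olide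
Product: 29 (6S,7R,8S)-15-acetoxy-8-{[(3R)-3,4-dihydroxy-2-methylidenebutanoyl]oxy}germacra-1(10),4,11(13)-trien-12,6-olide
Conditions: AcOH/H2O (4:1), 35 °C
Reagents that add atoms: none
Why: Acid-catalysed acetonide hydrolysis frees the side-chain diol before the acid-sensitive allylic hydroperoxide is introduced.

**Step 20**
Reactants: 29 (6S,7R,8S)-15-acetoxy-8-{[(3R)-3,4-dihydroxy-2-methylidenebutanoyl]oxy}germacra-1(10),4,11(13)-trien-12,6-olide
Product: 30 (1R,6S,7R,8S)-15-acetoxy-8-{[(3R)-3,4-dihydroxy-2-methylidenebutanoyl]oxy}-1-hydroperoxygermacra-4,10(14),11(13)-trien-12,6-olide (CNP0307408.1)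
Conditions: O2, visible light, tetraphenylporphyrin (1 mol%), CH2Cl2, −20 °C
Reagents that add atoms: oxygen, O=O
Why: The Schenck ene reaction of singlet oxygen should take place at the only electron-rich olefin (C1=C10; C4=C5 is deactivated by two allylic C–O bonds and the acrylates are electron-poor), abstract hydrogen from the C14 methyl on the more substituted side (cis effect) and bind oxygen to C1 from the exposed outer face of the ten-membered ring, which sets C1 as R.

**Compound list**

1 | 2-butyne-1,4-diol | OCC#CCO | starting material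
2 | 4-[(tert-butyldimethylsilyl)oxy]but-2-yn-1-ol | OCC#CCO[Si](C)(C)C(C)(C)C | intermediate
3 | cyclic sodium alkenylaluminate from 2 (five-membered O–Al–C ring, not isolated) | [Na+].COCCO[Al-]1(OCCOC)OCC=C1CO[Si](C)(C)C(C)(C)C | intermediate
4 | (2Z)-4-[(tert-butyldimethylsilyl)oxy]-3-iodobut-2-en-1-ol | OC/C=C(\I)CO[Si](C)(C)C(C)(C)C | intermediate
5 | (2E)-3-{[(tert-butyldimethylsilyl)oxy]methyl}penta-2,4-dien-1-ol | OC/C=C(/CO[Si](C)(C)C(C)(C)C)C=C | intermediate
6 | (R)-glycidol | OC[C@@H]1CO1 | starting material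
7 | (2S)-pent-4-yne-1,2-diol | OC[C@@H](O)CC#C | intermediate
8 | (2S)-1,2-bis[(triethylsilyl)oxy]pent-4-yne | CC[Si](CC)(CC)OC[C@@H](O[Si](CC)(CC)CC)CC#C | intermediate
9 | (E)-alkenyldimethylalane from 8 (not isolated) | CC[Si](CC)(CC)OC[C@@H](O[Si](CC)(CC)CC)C/C(C)=C/[Al](C)C | intermediate
10 | (2S,4E)-5-iodo-4-methyl-1,2-bis[(triethylsilyl)oxy]pent-4-ene | CC[Si](CC)(CC)OC[C@@H](O[Si](CC)(CC)CC)C/C(C)=C/I | intermediate
11 | (2S,4E)-5-iodo-4-methyl-2-[(triethylsilyl)oxy]pent-4-enal | O=C[C@@H](O[Si](CC)(CC)CC)C/C(C)=C/I | intermediate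
12 | methyl acrylate | C=CC(=O)OC | starting material
13 | methyl (4S,6E)-3-hydroxy-7-iodo-6-methyl-2-methylidene-4-[(triethylsilyl)oxy]hept-6-enoate, C3 epimers | COC(=O)C(=C)C(O)[C@@H](O[Si](CC)(CC)CC)C/C(C)=C/I | intermediate
14 | B-alkyl-9-BBN borinate of 5 (boron on C2 and on O6, not isolated) | O(C/C=C(/CO[Si](C)(C)C(C)(C)C)CCB1C2CCCC1CCC2)B1C2CCCC1CCC2 | intermediate
15 | methyl (4S,6E,10E)-10-{[(tert-butyldimethylsilyl)oxy]methyl}-3,12-dihydroxy-6-methyl-2-methylidene-4-[(triethylsilyl)oxy]dodeca-6,10-dienoate, C3 epimers | OC/C=C(/CO[Si](C)(C)C(C)(C)C)CC/C=C(\C)C[C@H](O[Si](CC)(CC)CC)C(O)C(=C)C(=O)OC | intermediate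
16 | methyl (4S,6E,10E)-10-{[(tert-butyldimethylsilyl)oxy]methyl}-3-hydroxy-6-methyl-2-methylidene-12-oxo-4-[(triethylsilyl)oxy]dodeca-6,10-dienoate, C3 epimers | O=C/C=C(/CO[Si](C)(C)C(C)(C)C)CC/C=C(\C)C[C@H](O[Si](CC)(CC)CC)C(O)C(=C)C(=O)OC | intermediate
17 | methyl (2Z,4S,6E,10E)-2-(bromomethyl)-10-{[(tert-butyldimethylsilyl)oxy]methyl}-6-methyl-12-oxo-4-[(triethylsilyl)oxy]dodeca-2,6,10-trienoate | O=C/C=C(/CO[Si](C)(C)C(C)(C)C)CC/C=C(\C)C[C@H](O[Si](CC)(CC)CC)/C=C(\CBr)C(=O)OC | intermediate
18 | allylchromium dichloride from 17 (trivalent chromium on C13, not isolated) | O=C/C=C(/CO[Si](C)(C)C(C)(C)C)CC/C=C(\C)C[C@H](O[Si](CC)(CC)CC)/C=C(\C[Cr](Cl)Cl)C(=O)OC | intermediate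
19 | chromium alkoxide of the ten-membered seco hydroxy ester (C6–C7 bond formed, configured as in 20, not isolated) | COC(=O)C(=C)[C@H]1[C@@H](O[Cr](Cl)Cl)/C=C(/CO[Si](C)(C)C(C)(C)C)CC/C=C(\C)C[C@@H]1O[Si](CC)(CC)CC | intermediate
20 | (6S,7S,8S)-15-[(tert-butyldimethylsilyl)oxy]-8-[(triethylsilyl)oxy]germacra-1(10),4,11(13)-trien-12,6-olide; 1(10)E, C3 and C6 cis at C4=C5, cis-fused lactone; C7 reads S only because the silyl ether raises the rank of C8, the spatial arrangement is that of 7R in the target | C=C1C(=O)O[C@H]2/C=C(/CO[Si](C)(C)C(C)(C)C)CC/C=C(\C)C[C@H](O[Si](CC)(CC)CC)[C@@H]12 | intermediate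
21 | (6S,7R,8S)-8,15-dihydroxygermacra-1(10),4,11(13)-trien-12,6-olide | C=C1C(=O)O[C@H]2/C=C(/CO)CC/C=C(\C)C[C@H](O)[C@@H]12 | intermediate
22 | (6S,7R,8S)-15-acetoxy-8-hydroxygermacra-1(10),4,11(13)-trien-12,6-olide | C=C1C(=O)O[C@H]2/C=C(/COC(C)=O)CC/C=C(\C)C[C@H](O)[C@@H]12 | intermediate
23 | 2-[(4R)-2,2-dimethyl-1,3-dioxolan-4-yl]ethanol | OCC[C@@H]1COC(C)(C)O1 | starting material
24 | 2-[(4R)-2,2-dimethyl-1,3-dioxolan-4-yl]acetaldehyde | O=CC[C@@H]1COC(C)(C)O1 | intermediate
25 | 2-[(4R)-2,2-dimethyl-1,3-dioxolan-4-yl]prop-2-enal | C=C(C=O)[C@@H]1COC(C)(C)O1 | intermediate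
26 | 2-[(4R)-2,2-dimethyl-1,3-dioxolan-4-yl]prop-2-enoic acid | C=C(C(=O)O)[C@@H]1COC(C)(C)O1 | intermediate
27 | mixed anhydride of 26 with 2,4,6-trichlorobenzoic acid (not isolated) | C=C(C(=O)OC(=O)c1c(Cl)cc(Cl)cc1Cl)[C@@H]1COC(C)(C)O1 | intermediate
28 | (6S,7R,8S)-15-acetoxy-8-{2-[(4R)-2,2-dimethyl-1,3-dioxolan-4-yl]prop-2-enoyloxy}germacra-1(10),4,11(13)-trien-12,6-olide | C=C1C(=O)O[C@H]2/C=C(/COC(C)=O)CC/C=C(\C)C[C@H](OC(=O)C(=C)[C@@H]3COC(C)(C)O3)[C@@H]12 | intermediate
29 | (6S,7R,8S)-15-acetoxy-8-{[(3R)-3,4-dihydroxy-2-methylidenebutanoyl]oxy}germacra-1(10),4,11(13)-trien-12,6-olide | C=C1C(=O)O[C@H]2/C=C(/COC(C)=O)CC/C=C(\C)C[C@H](OC(=O)C(=C)[C@@H](O)CO)[C@@H]12 | intermediate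
30 | (1R,6S,7R,8S)-15-acetoxy-8-{[(3R)-3,4-dihydroxy-2-methylidenebutanoyl]oxy}-1-hydroperoxygermacra-4,10(14),11(13)-trien-12,6-olide (CNP0307408.1) | C=C1C(=O)O[C@H]2/C=C(/COC(C)=O)CC[C@@H](OO)C(=C)C[C@H](OC(=O)C(=C)[C@@H](O)CO)[C@@H]12 | target

**Step count and risks**

Total step count: 20. Longest linear sequence: 14 steps (steps 4 to 14 and 18 to 20, from (R)-glycidol).

Steps most likely to fail:

1. Step 12. Intermolecular allylation may outrun the ten-membered ring closure, the C8 silyloxy group may be lost by reductive 1,4-elimination at the allylchromium stage, or a boat transition state may erode the C6/C7 relationship. The fallback sets out from 17 and returns at 20. The bromide is converted with Bu3SnSnBu3 and Pd(PPh3)4 in THF into the isolable allylic stannane F1. F1 is cyclized without any reducing metal by BF3·OEt2 in CH2Cl2 at −78 °C under high dilution; this Lewis-acid-promoted SE2' addition runs through an open transition state, is syn-selective whatever the allyl geometry, and the C9 tether again fixes the face at C7. The product is the seco hydroxy ester F2, which is lactonized with PPTS in benzene to 20.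

2. Step 20. Singlet oxygen may attack the other face of C1=C10 if the macrocycle populates a conformer that exposes it (C1 epimer), or hydrogen may be abstracted from C2 to give the tertiary C10 hydroperoxide. The fallback sets out from 28 and returns at 30. Photooxygenation of the acetonide 28 under the conditions of step 20 would then give the C1-epimeric hydroperoxide acetonide F3. Reduction with PPh3 gives the (1S)-allylic alcohol F4, and MsCl/Et3N at −65 °C gives the mesylate F5. Perhydrolysis with anhydrous H2O2 in Et2O at low temperature (SN2 displacement with inversion, kept cold to suppress SN2' attack at C14) gives the (1R)-hydroperoxide acetonide F6. Hydrolysis of the acetonide as in step 19 gives 30.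

3. Step 9. The base- and palladium-sensitive Baylis–Hillman unit of 13 may undergo retro-aldol cleavage, conjugate addition or Heck-type insertion of the alkenylpalladium into its acrylate during the coupling, and the diene may be hydroborated twice. The fallback sets out from 5 and 10 and returns at 16. Borinate 14 is coupled under the same conditions with the robust bis-silyl ether 10 to give the coupled alcohol F7. A Swern oxidation with excess reagent oxidizes the allylic alcohol and converts the primary triethylsilyl ether directly into the aldehyde, giving the dialdehyde F8. The Morita–Baylis–Hillman reaction with methyl acrylate and DABCO is then run on F8, where the α-silyloxy aldehyde is far more electrophilic than the β,β-disubstituted enal, and gives 16.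

Further compounds
F1 | step 12 | methyl (2Z,4S,6E,10E)-10-{[(tert-butyldimethylsilyl)oxy]methyl}-6-methyl-12-oxo-2-[(tributylstannyl)methyl]-4-[(triethylsilyl)oxy]dodeca-2,6,10-trienoate (allylic stannane) | O=C/C=C(/CO[Si](C)(C)C(C)(C)C)CC/C=C(\C)C[C@H](O[Si](CC)(CC)CC)/C=C(\C[Sn](CCCC)(CCCC)CCCC)C(=O)OC
F2 | step 12 | ten-membered seco hydroxy ester (free C6 hydroxyl, methyl 2-substituted acrylate on C7, configured as in 20) | COC(=O)C(=C)[C@H]1[C@@H](O)/C=C(/CO[Si](C)(C)C(C)(C)C)CC/C=C(\C)C[C@@H]1O[Si](CC)(CC)CC
F3 | step 20 | (1S)-hydroperoxide acetonide, C1 epimer of F6 | C=C1C(=O)O[C@H]2/C=C(/COC(C)=O)CC[C@H](OO)C(=C)C[C@H](OC(=O)C(=C)[C@@H]3COC(C)(C)O3)[C@@H]12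
F4 | step 20 | (1S)-allylic alcohol acetonide | C=C1C(=O)O[C@H]2/C=C(/COC(C)=O)CC[C@H](O)C(=C)C[C@H](OC(=O)C(=C)[C@@H]3COC(C)(C)O3)[C@@H]12
F5 | step 20 | (1S)-methanesulfonate acetonide | C=C1C(=O)O[C@H]2/C=C(/COC(C)=O)CC[C@H](OS(C)(=O)=O)C(=C)C[C@H](OC(=O)C(=C)[C@@H]3COC(C)(C)O3)[C@@H]12
F6 | step 20 | (1R)-hydroperoxide acetonide, acetonide of 30 | C=C1C(=O)O[C@H]2/C=C(/COC(C)=O)CC[C@@H](OO)C(=C)C[C@H](OC(=O)C(=C)[C@@H]3COC(C)(C)O3)[C@@H]12
F7 | step 9 | (2E,6E,9S)-3-{[(tert-butyldimethylsilyl)oxy]methyl}-7-methyl-9,10-bis[(triethylsilyl)oxy]deca-2,6-dien-1-ol | OC/C=C(/CO[Si](C)(C)C(C)(C)C)CC/C=C(\C)C[C@H](O[Si](CC)(CC)CC)CO[Si](CC)(CC)CC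
F8 | step 9 | (2S,4E,8E)-8-{[(tert-butyldimethylsilyl)oxy]methyl}-4-methyl-2-[(triethylsilyl)oxy]deca-4,8-dienedial | O=C/C=C(/CO[Si](C)(C)C(C)(C)C)CC/C=C(\C)C[C@H](O[Si](CC)(CC)CC)C=O
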